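**Retrosynthetic overview**

1. Structural feature: ring B (five-membered; C1, C2, C3, C3a, C7a) carries at C1, next to the C2 ketone, the oxygenated two-carbon branch C1'(OAc)–CH3. Ring B together with C1' is therefore read as a contracted six-membered ring (C1', C1, C2, C3, C3a, C7a) in which C1' was a methyl carbinol.
2. Target ⇒ C1-acetyl cis-hydrindane 27 (C1' acetate, C5 and C6 esters, Sharpless epoxide and methyl ester on the C7 side chain, and the C2 ketone come last) ⇒ semipinacol ring contraction of the cis-decalin cis-diol monomesylate 25, in which C7a shifts from C1' to C1.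
3. 25 ⇒ cis-decalin vinylogous ester 13 (methyl addition at C1', enol-ether oxidation to the C2 ketal, C1 ketone reduction; ring A by Saegusa oxidation, Luche reduction, epoxide-to-allylic-alcohol isomerisation) ⇒ endo Diels–Alder of 2-methoxy-1,4-benzoquinone 8 with silyloxy triene 7.
4. Ring order: the six-membered precursor of ring B comes from the quinone, ring A is closed by the [4+2] step (step 5), ring B by the contraction (step 19), the oxirane by Sharpless epoxidation (step 29).

Key step: step 19

Locants: indane-type numbering of the target (C1–C7a; C1' is the carbinol/acetyl carbon). The decalin intermediates keep these labels; their second six-membered ring is C1'–C1–C2–C3–C3a–C7a. α is the face of H3a and H7a, β the opposite face. PMB = 4-methoxybenzyl.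

Assumption: (R)-2-methylbutanoic acid 31 is taken as a purchased, enantiopure starting material.

Assumption: asymmetric induction by the titanium–BINOL Diels–Alder catalyst is expected by analogy with 2-alkoxyquinone/silyloxydiene cases; the ligand enantiomer that leads to 9 is assigned by a test reaction.

**Route**

Step 1
Reactants: 1 3-chloro-2-(chloromethyl)prop-1-ene; 2 4-methoxybenzyl alcohol
Product: 3 2-(chloromethyl)allyl 4-methoxybenzyl ether
Conditions: NaH, Bu4NI (cat.), THF, 0 °C → rt (1 in threefold excess)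
Reagents that add atoms: none
Why: Williamson ether synthesis (SN2 of the sodium alkoxide at one allylic chloride), the excess of the symmetric dichloride keeping the second displacement low.

Step 2
Reactants: 3 2-(chloromethyl)allyl 4-methoxybenzyl ether; 4 (E)-but-2-enal
Product: 5 (5E)-2-[(4-methoxybenzyloxy)methyl]hepta-1,5-dien-4-ol (racemic)
Conditions: Zn dust, NaI (cat.), THF/sat. aq. NH4Cl, 0 °C → rt
Reagents that add atoms: none
Why: Barbier-type zinc allylation adds 1,2 to the enal; the 2-substituted allyl unit is symmetric, so there is no regiochemical issue, and the new carbinol centre is erased in step 3.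

Step 3
Reactants: 5 (5E)-2-[(4-methoxybenzyloxy)methyl]hepta-1,5-dien-4-ol
Product: 6 (5E)-2-[(4-methoxybenzyloxy)methyl]hepta-1,5-dien-4-one
Conditions: MnO2 (activated, excess), CH2Cl2, rt
Reagents that add atoms: none
Why: MnO2 oxidation of the allylic alcohol under neutral conditions gives the enone without moving the β,γ-double bond into conjugation.

Step 4
Reactants: 6 (5E)-2-[(4-methoxybenzyloxy)methyl]hepta-1,5-dien-4-one
Product: 7 (3Z,5E)-2-[(4-methoxybenzyloxy)methyl]-4-(triisopropylsilyloxy)hepta-1,3,5-triene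
Conditions: TIPSOTf, Et3N, CH2Cl2, −78 → 0 °C
Reagents that add atoms: triisopropylsilyl trifluoromethanesulfonate, CC(C)[Si](OS(=O)(=O)C(F)(F)F)(C(C)C)C(C)C
Why: Soft enolisation (silyl enol ether formation) removes the doubly activated C3 hydrogen between carbonyl and alkene and gives the conjugated (Z)-dienol ether, in which the substituents on both diene termini point outward as the Diels–Alder step needs.

Step 5
Reactants: 7 (3Z,5E)-2-[(4-methoxybenzyloxy)methyl]-4-(triisopropylsilyloxy)hepta-1,3,5-triene; 8 2-methoxy-1,4-benzoquinone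
Product: 9 Diels–Alder adduct (cis-decalin methoxy-enedione with ring A TIPS enol ether)
Conditions: TiCl2(BINOLate) (10 mol%, from TiCl2(OiPr)2 and BINOL of the enantiomeric series that gives 9), 4 Å MS, CH2Cl2/toluene, −40 °C
Reagents that add atoms: none
Why: Diels–Alder reaction under chiral titanium–BINOL Lewis-acid catalysis: chelation of the tetravalent titanium centre by the methoxy oxygen and the adjacent carbonyl makes the quinone carbon β to that carbonyl (future C7a) take the silyl-enol-ether terminus of the diene (future C7), the endo transition state on the unsubstituted quinone double bond sets the cis ring fusion (H3a, H7a α) with the C4 methyl and the C7 side chain β, and the ligand selects the enantioface.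

Step 6
Reactants: 9 Diels–Alder adduct
Product: 10 C3 tosylhydrazone of 9
Conditions: TsNHNH2 (1.05 equiv), 4 Å MS, THF, rt
Reagents that add atoms: 4-methylbenzenesulfonohydrazide, Cc1ccc(cc1)S(=O)(=O)NN
Why: Hydrazone condensation is chemoselective for the C3 ketone because the C1' carbonyl is deactivated as a vinylogous ester, and the neutral conditions avoid enolisation of the enedione.

Step 7
Reactants: 10 C3 tosylhydrazone of 9
Product: 13 cis-decalin vinylogous ester (C1' ketone; C2 methoxy enol ether; C3 methylene), via allylic diazene 11 (not isolated), via deconjugated enol ether ketone 12 (not isolated)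
Conditions: catecholborane, CHCl3, 0 °C; NaOAc·3H2O, 60 °C; then DBU (cat.), CH2Cl2, rt
Reagents that add atoms: none
Why: Kabalka reductive transposition of a conjugated tosylhydrazone (1,2-reduction, loss of sulfinate, retro-ene loss of N2 from the allylic diazene) removes the C3 oxygen, and base-mediated conjugation of the β,γ-isomer 12 gives the vinylogous ester without touching C3a or C7a.

Step 8
Reactants: 13 cis-decalin vinylogous ester
Product: 14 ring A enone (C6 ketone, C4=C5, C4 methyl)
Conditions: Pd(OAc)2 (1.1 equiv), MeCN/CH2Cl2, rt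
Reagents that add atoms: none
Why: Saegusa–Ito oxidation of the TIPS enol ether: palladation at C5 and syn β-hydride elimination of the only β-hydrogen (H4, α) give the 4-methyl enone; the temporary C4 stereocentre disappears.

Step 9
Reactants: 14 ring A enone
Product: 15 C6 β-allylic alcohol
Conditions: NaBH4, CeCl3·7H2O, MeOH, −78 °C
Reagents that add atoms: none
Why: Luche 1,2-reduction delivers hydride to the α face of the C6 ketone, the β face being screened by the C7 side chain and the pseudoaxial C7a–C1' bond, so the 6β-hydroxyl (cis to the C7 substituent) is set; the vinylogous ester is inert.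

Step 10
Reactants: 15 C6 β-allylic alcohol
Product: 16 C6 TBS ether
Conditions: TBSOTf, 2,6-lutidine, CH2Cl2, −78 °C
Reagents that add atoms: tert-butyldimethylsilyl trifluoromethanesulfonate, CC(C)(C)[Si](C)(C)OS(=O)(=O)C(F)(F)F
Why: Silylation of the hindered secondary alcohol protects C6–O and removes its syn-directing effect before the epoxidation.

Step 11
Reactants: 16 C6 TBS ether
Product: 17 C4,C5 α-epoxide
Conditions: mCPBA (1.05 equiv), NaHCO3, CH2Cl2, 0 °C
Reagents that add atoms: 3-chloroperoxybenzoic acid, OOC(=O)c1cccc(Cl)c1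
Why: Prilezhaev epoxidation takes the trisubstituted C4=C5 bond (the most electron-rich alkene) from the convex α face, anti to the 6β-silyloxy group, which sets the C5–O bond α.

Step 12
Reactants: 17 C4,C5 α-epoxide
Product: 18 C1' tertiary allylic alcohol (C1=C2 methyl enol ether retained)
Conditions: MeLi, THF, −78 °C; aq. NaHCO3 quench
Reagents that add atoms: methyllithium, [Li]C
Why: 1,2-Addition of MeLi to the vinylogous ester (first stage of a Stork–Danheiser sequence, stopped before hydrolysis) occurs from the convex α face of the cis-decalin, giving the 1'β-hydroxyl and 1'α-methyl group.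

Step 13
Reactants: 18 C1' tertiary allylic alcohol
Product: 20 C1 hydroxy C2 dimethyl ketal (C1 epimers), via 2-methoxyoxirane 19 (not isolated)
Conditions: dimethyldioxirane (acetone solution, 1.05 equiv), K2CO3, CH2Cl2/MeOH, −78 → −20 °C
Reagents that add atoms: dimethyldioxirane, CC1(C)OO1; methanol, CO
Why: Rubottom-type epoxidation of the electron-rich enol ether under neutral conditions, followed by methanolysis of the 2-methoxyoxirane, gives the α-hydroxy dimethyl ketal; the C1 configuration is left open because it is reset in steps 14 and 15.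

Step 14
Reactants: 20 C1 hydroxy C2 dimethyl ketal
Product: 21 C1 ketone
Conditions: Dess–Martin periodinane, NaHCO3, CH2Cl2, 0 °C → rt
Reagents that add atoms: none
Why: Dess–Martin oxidation of the secondary alcohol converges both C1 epimers on one ketone without glycol cleavage or loss of the ketal.

Step 15
Reactants: 21 C1 ketone
Product: 22 cis-C1',C1-diol (1β-OH)
Conditions: NaBH4, MeOH, −20 °C
Reagents that add atoms: none
Why: Borohydride reduction by axial attack on the convex α face (in the chair with C7 equatorial the β face is flanked by the axial 1'-hydroxyl and an axial ketal methoxyl) gives the equatorial 1β-alcohol cis to the 1'β-hydroxyl.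

Step 16
Reactants: 22 cis-C1',C1-diol
Product: 23 triol with C4 exo-methylene and 5α-OH
Conditions: Et2AlCl, LiTMP (→ Et2AlTMP, 5 equiv), toluene, 0 °C → rt
Reagents that add atoms: none
Why: Yamamoto isomerisation of a trisubstituted epoxide with diethylaluminium tetramethylpiperidide: syn β-elimination takes a proton of the C4 methyl group and opens the tertiary C4–O bond, so the exocyclic methylene forms and the untouched C5–O bond keeps its α configuration.

Step 17
Reactants: 23 triol
Product: 24 C5 TES ether
Conditions: TESCl (1.1 equiv), imidazole, CH2Cl2, −20 °C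
Reagents that add atoms: chlorotriethylsilane, CC[Si](Cl)(CC)CC
Why: Silylation selects the allylic C5 hydroxyl because the C1 hydroxyl lies between two fully substituted carbons and the C1' hydroxyl is tertiary.

Step 18
Reactants: 24 C5 TES ether
Product: 25 cis-diol monomesylate (key precursor)
Conditions: MsCl, Et3N, DMAP (cat.), CH2Cl2, 0 °C → rt
Reagents that add atoms: methanesulfonyl chloride, CS(=O)(=O)Cl
Why: Mesylation through sulfene converts the only remaining secondary hydroxyl (C1, retention) into the leaving group while the tertiary C1' hydroxyl stays free.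

Step 19
Reactants: 25 cis-diol monomesylate
Product: 27 C1-acetyl cis-hydrindane, via potassium alkoxide 26 (not isolated)
Conditions: KOtBu (1.1 equiv), THF, −20 → 0 °C; pH 7 phosphate buffer quench
Reagents that add atoms: none
Why: KOtBu deprotonates the tertiary C1' carbinol to alkoxide 26, whose oxygen pushes the ring bond C1'–C7a, held antiperiplanar to the equatorial C1–OMs bond, onto C1 as mesylate leaves, so that C1–C7a forms, C7a–C1' breaks and C1' becomes the acetyl carbonyl carbon. This is the pinacol-type (semipinacol) ring contraction known for cyclohexane cis-1,2-diol monosulfonates with a tertiary carbinol, which give acylcyclopentanes. Ring B is closed not by a cyclisation but by this concerted suprafacial 1,2-alkyl shift (a formal intramolecular SN2 at C1), which contracts the six-membered ring C1'–C1–C2–C3–C3a–C7a to the five-membered ring C1–C2–C3–C3a–C7a. The new stereocentre C1 arises by inversion at the mesylate carbon with retention at the migrating C7a, so the β-mesylate gives the β-acetyl group with H1 cis to H7a, and no enolate protonation is involved. The step needs ring-bond migration in preference to methyl migration, epoxide closure, elimination and epimerisation: the chair with C7 and the mesylate equatorial puts only the ring bond anti to the leaving group, the cis-diol geometry rules out epoxide formation, the quaternary C1' and the C2 ketal leave no β-hydrogen or enolisable position, and the small excess of base at low temperature with a buffered quench protects the α-stereocentre of the product ketone.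

Step 20
Reactants: 27 C1-acetyl cis-hydrindane
Product: 28 (S)-C1' carbinol
Conditions: (R)-2-methyl-CBS-oxazaborolidine (0.5 equiv), catecholborane, toluene, −78 °C
Reagents that add atoms: none
Why: Corey–Bakshi–Shibata reduction under reagent control: with methyl as the small and C1 as the large substituent the (R)-catalyst gives the (S)-carbinol, and catecholborane at low temperature leaves the two 1,1-disubstituted alkenes alone.

Step 21
Reactants: 28 (S)-C1' carbinol
Product: 29 C1' acetate
Conditions: Ac2O, pyridine, DMAP (cat.), CH2Cl2, rt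
Reagents that add atoms: acetic anhydride, CC(=O)OC(C)=O
Why: DMAP-catalysed acetylation of the only free hydroxyl installs the C1' acetate with retention.

Step 22
Reactants: 29 C1' acetate
Product: 30 C5 alcohol
Conditions: PPTS (cat.), MeOH, 0 °C → rt
Reagents that add atoms: none
Why: Acid-catalysed methanolysis removes the triethylsilyl ether while the hindered C6 TBS ether and the PMB ether survive and the dimethyl ketal only undergoes degenerate exchange in methanol.

Step 23
Reactants: 30 C5 alcohol; 31 (R)-2-methylbutanoic acid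
Product: 32 C5 (R)-2-methylbutanoate
Conditions: DCC, DMAP, CH2Cl2, 0 °C → rt
Reagents that add atoms: none
Why: Steglich esterification acylates the allylic 5α-hydroxyl with retention at C5 and without touching the α-stereocentre of the acid.

Step 24
Reactants: 32 C5 (R)-2-methylbutanoate
Product: 33 C6 alcohol
Conditions: HF·pyridine, pyridine, THF, 0 °C → rt
Reagents that add atoms: none
Why: Buffered fluoride desilylation frees the 6β-hydroxyl; acyl migration from the trans-diaxial C5 ester is geometrically disfavoured.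

Step 25
Reactants: 34 ethyl but-2-ynoate
Product: 35 ethyl (E)-3-methylpent-2-enoate
Conditions: EtMgBr, CuI (10 mol%), THF, −78 °C; sat. aq. NH4Cl at −78 °C
Reagents that add atoms: ethylmagnesium bromide, CC[Mg]Br
Why: Copper-catalysed syn-carbometalation (conjugate addition) of the ynoate and protonation at low temperature with retention place the ester cis to the methyl group, which is the E isomer.

Step 26
Reactants: 35 ethyl (E)-3-methylpent-2-enoate
Product: 36 (E)-3-methylpent-2-enoic acid
Conditions: LiOH, THF/H2O, rt; then 1 M HCl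
Reagents that add atoms: lithium hydroxide, [Li+].[OH-]
Why: Saponification under mild conditions gives the acid without isomerising the trisubstituted double bond.

Step 27
Reactants: 33 C6 alcohol; 36 (E)-3-methylpent-2-enoic acid
Product: 37 C5,C6 diester
Conditions: DCC, DMAP (1 equiv), CH2Cl2, rt → 40 °C
Reagents that add atoms: none
Why: Steglich esterification with stoichiometric DMAP acylates the hindered axial 6β-hydroxyl before the side-chain ester exists, so lactonisation onto C6–O cannot occur; the alkene geometry is retained.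

Step 28
Reactants: 37 C5,C6 diester
Product: 38 side-chain allylic alcohol
Conditions: DDQ, CH2Cl2/pH 7 buffer, 0 °C
Reagents that add atoms: none
Why: Oxidative cleavage of the PMB ether by DDQ frees the primary allylic alcohol and leaves the esters, the ketal and the alkenes untouched.

Step 29
Reactants: 38 side-chain allylic alcohol
Product: 39 epoxy alcohol
Conditions: Ti(OiPr)4 (20 mol%), D-(−)-diisopropyl tartrate (24 mol%), tBuOOH, 4 Å MS, CH2Cl2, −20 °C
Reagents that add atoms: tert-butyl hydroperoxide, CC(C)(C)OO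
Why: Sharpless asymmetric epoxidation of the 2-substituted allylic alcohol under reagent control: the D-(−)-tartrate gives the (R)-2-(hydroxymethyl)oxirane, which becomes the (S)-glycidate after oxidation, and the acylated C5 oxygen keeps the C4 methylene from competing.

Step 30
Reactants: 39 epoxy alcohol
Product: 40 epoxy acid
Conditions: TEMPO (cat.), PhI(OAc)2, MeCN/pH 7 phosphate buffer, rt
Reagents that add atoms: water, O
Why: TEMPO/PhI(OAc)2 oxidation takes the primary alcohol through the aldehyde hydrate to the carboxylic acid; the epoxide carbon has no α-hydrogen, so it cannot epimerise.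

Step 31
Reactants: 40 epoxy acid
Product: 41 methyl glycidate with C2 dimethyl ketal
Conditions: TMSCHN2, toluene/MeOH, 0 °C
Reagents that add atoms: trimethylsilyldiazomethane, C[Si](C)(C)C=[N+]=[N-]
Why: Esterification with diazomethane generated from TMSCHN2 and methanol is neutral and spares the epoxide and the other three esters.

Step 32
Reactants: 41 methyl glycidate with C2 dimethyl ketal
Product: 42 target CNP0251769.2
Conditions: PPTS (cat.), acetone/H2O (10:1), rt → 40 °C
Reagents that add atoms: water, O
Why: Mild acid-catalysed hydrolysis of the dimethyl ketal unveils the C2 ketone last, so the base-sensitive β-acetoxy ketone and the epimerisable C1 centre are never exposed to base.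

**Compound list**

1 | 3-chloro-2-(chloromethyl)prop-1-ene | ClCC(=C)CCl | starting material
2 | 4-methoxybenzyl alcohol | COc1ccc(CO)cc1 | starting material
3 | 2-(chloromethyl)allyl 4-methoxybenzyl ether | ClCC(=C)COCc1ccc(OC)cc1 | intermediate
4 | (E)-but-2-enal | C/C=C/C=O | starting material
5 | (5E)-2-[(4-methoxybenzyloxy)methyl]hepta-1,5-dien-4-ol (racemic) | C/C=C/C(O)CC(=C)COCc1ccc(OC)cc1 | intermediate
6 | (5E)-2-[(4-methoxybenzyloxy)methyl]hepta-1,5-dien-4-one | C/C=C/C(=O)CC(=C)COCc1ccc(OC)cc1 | intermediate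
7 | (3Z,5E)-2-[(4-methoxybenzyloxy)methyl]-4-(triisopropylsilyloxy)hepta-1,3,5-triene | C/C=C/C(O[Si](C(C)C)(C(C)C)C(C)C)=C/C(=C)COCc1ccc(OC)cc1 | intermediate
8 | 2-methoxy-1,4-benzoquinone | COC1=CC(=O)C=CC1=O | starting material
9 | Diels–Alder adduct: cis-decalin with C1' and C3 ketones and C1=C2 bearing OMe at C2; ring A with 4β-methyl, C5=C6 bearing OTIPS at C6, 7β-[3-(PMB-oxy)prop-1-en-2-yl]; H3a, H7a, H4, H7 α | C[C@H]1[C@H]2C(=O)C(OC)=CC(=O)[C@H]2[C@@H](C(=C)COCc3ccc(OC)cc3)C(O[Si](C(C)C)(C(C)C)C(C)C)=C1 | intermediate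
10 | 9 with the C3 ketone as its tosylhydrazone | C[C@H]1[C@H]2C(=NNS(=O)(=O)c4ccc(C)cc4)C(OC)=CC(=O)[C@H]2[C@@H](C(=C)COCc3ccc(OC)cc3)C(O[Si](C(C)C)(C(C)C)C(C)C)=C1 | intermediate
11 | allylic diazene (C3–N=NH, C1=C2 methyl enol ether, C1' ketone) | C[C@H]1[C@H]2C(N=N)C(OC)=CC(=O)[C@H]2[C@@H](C(=C)COCc3ccc(OC)cc3)C(O[Si](C(C)C)(C(C)C)C(C)C)=C1 | intermediate (not isolated)
12 | deconjugated isomer (C2=C3 methyl enol ether, C1 methylene, C1' ketone) | C[C@H]1[C@H]2C=C(OC)CC(=O)[C@H]2[C@@H](C(=C)COCc3ccc(OC)cc3)C(O[Si](C(C)C)(C(C)C)C(C)C)=C1 | intermediate (not isolated)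
13 | vinylogous ester: C1' ketone, C1=C2 with OMe at C2, C3 methylene; ring A as in 9 | C[C@H]1[C@H]2CC(OC)=CC(=O)[C@H]2[C@@H](C(=C)COCc3ccc(OC)cc3)C(O[Si](C(C)C)(C(C)C)C(C)C)=C1 | intermediate
14 | as 13, ring A now C6 ketone with C4=C5 and C4 methyl | CC=1[C@H]2CC(OC)=CC(=O)[C@H]2[C@@H](C(=C)COCc3ccc(OC)cc3)C(=O)C=1 | intermediate
15 | as 14 with 6β-OH (cis to the C7 side chain) | CC=1[C@H]2CC(OC)=CC(=O)[C@H]2[C@@H](C(=C)COCc3ccc(OC)cc3)[C@@H](O)C=1 | intermediate
16 | 6β-OTBS ether of 15 | CC=1[C@H]2CC(OC)=CC(=O)[C@H]2[C@@H](C(=C)COCc3ccc(OC)cc3)[C@@H](O[Si](C)(C)C(C)(C)C)C=1 | intermediate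
17 | as 16 with 4α,5α-epoxide (4β-methyl) | C[C@@]14[C@H]2CC(OC)=CC(=O)[C@H]2[C@@H](C(=C)COCc3ccc(OC)cc3)[C@@H](O[Si](C)(C)C(C)(C)C)[C@@H]1O4 | intermediate
18 | as 17 with C1' = C(CH3)(OH), 1'β-OH and 1'α-methyl; C1=C2 methyl enol ether | C[C@@]14[C@H]2CC(OC)=C[C@@](C)(O)[C@H]2[C@@H](C(=C)COCc3ccc(OC)cc3)[C@@H](O[Si](C)(C)C(C)(C)C)[C@@H]1O4 | intermediate
19 | C1,C2 epoxide of the enol ether of 18 (2-methoxyoxirane, both faces) | C[C@@]14[C@H]2CC5(OC)OC5[C@@](C)(O)[C@H]2[C@@H](C(=C)COCc3ccc(OC)cc3)[C@@H](O[Si](C)(C)C(C)(C)C)[C@@H]1O4 | intermediate (not isolated)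
20 | as 18 with C2 dimethyl ketal and C1–OH (mixture of C1 epimers) | C[C@@]14[C@H]2CC(OC)(OC)C(O)[C@@](C)(O)[C@H]2[C@@H](C(=C)COCc3ccc(OC)cc3)[C@@H](O[Si](C)(C)C(C)(C)C)[C@@H]1O4 | intermediate
21 | C1 ketone of 20 | C[C@@]14[C@H]2CC(OC)(OC)C(=O)[C@@](C)(O)[C@H]2[C@@H](C(=C)COCc3ccc(OC)cc3)[C@@H](O[Si](C)(C)C(C)(C)C)[C@@H]1O4 | intermediate
22 | as 21 with 1β-OH, cis to 1'β-OH | C[C@@]14[C@H]2CC(OC)(OC)[C@@H](O)[C@@](C)(O)[C@H]2[C@@H](C(=C)COCc3ccc(OC)cc3)[C@@H](O[Si](C)(C)C(C)(C)C)[C@@H]1O4 | intermediate
23 | as 22, ring A now C4 exo-methylene, 5α-OH, 6β-OTBS | C=C1[C@H]2CC(OC)(OC)[C@@H](O)[C@@](C)(O)[C@H]2[C@@H](C(=C)COCc3ccc(OC)cc3)[C@@H](O[Si](C)(C)C(C)(C)C)[C@@H]1O | intermediate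
24 | 5α-OTES ether of 23 | C=C1[C@H]2CC(OC)(OC)[C@@H](O)[C@@](C)(O)[C@H]2[C@@H](C(=C)COCc3ccc(OC)cc3)[C@@H](O[Si](C)(C)C(C)(C)C)[C@@H]1O[Si](CC)(CC)CC | intermediate
25 | 1β-mesylate of 24 (cis-decalin cis-diol monomesylate, key precursor) | C=C1[C@H]2CC(OC)(OC)[C@@H](OS(C)(=O)=O)[C@@](C)(O)[C@H]2[C@@H](C(=C)COCc3ccc(OC)cc3)[C@@H](O[Si](C)(C)C(C)(C)C)[C@@H]1O[Si](CC)(CC)CC | intermediate
26 | potassium 1'-alkoxide of 25 | C=C1[C@H]2CC(OC)(OC)[C@@H](OS(C)(=O)=O)[C@@](C)([O-])[C@H]2[C@@H](C(=C)COCc3ccc(OC)cc3)[C@@H](O[Si](C)(C)C(C)(C)C)[C@@H]1O[Si](CC)(CC)CC.[K+] | intermediate (not isolated)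
27 | cis-hydrindane: 1β-acetyl, C2 dimethyl ketal, C4 exo-methylene, 5α-OTES, 6β-OTBS, 7β-[3-(PMB-oxy)prop-1-en-2-yl]; H1, H3a, H7a α | C=C1[C@H]2CC(OC)(OC)[C@@H](C(C)=O)[C@H]2[C@@H](C(=C)COCc3ccc(OC)cc3)[C@@H](O[Si](C)(C)C(C)(C)C)[C@@H]1O[Si](CC)(CC)CC | intermediate
28 | as 27 with 1β-[(1S)-1-hydroxyethyl] | C=C1[C@H]2CC(OC)(OC)[C@@H]([C@H](C)O)[C@H]2[C@@H](C(=C)COCc3ccc(OC)cc3)[C@@H](O[Si](C)(C)C(C)(C)C)[C@@H]1O[Si](CC)(CC)CC | intermediate
29 | acetate of 28 | C=C1[C@H]2CC(OC)(OC)[C@@H]([C@H](C)OC(C)=O)[C@H]2[C@@H](C(=C)COCc3ccc(OC)cc3)[C@@H](O[Si](C)(C)C(C)(C)C)[C@@H]1O[Si](CC)(CC)CC | intermediate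
30 | as 29 with 5α-OH | C=C1[C@H]2CC(OC)(OC)[C@@H]([C@H](C)OC(C)=O)[C@H]2[C@@H](C(=C)COCc3ccc(OC)cc3)[C@@H](O[Si](C)(C)C(C)(C)C)[C@@H]1O | intermediate
31 | (R)-2-methylbutanoic acid | CC[C@@H](C)C(=O)O | starting material
32 | 5α-[(R)-2-methylbutanoate] of 30 | C=C1[C@H]2CC(OC)(OC)[C@@H]([C@H](C)OC(C)=O)[C@H]2[C@@H](C(=C)COCc3ccc(OC)cc3)[C@@H](O[Si](C)(C)C(C)(C)C)[C@@H]1OC(=O)[C@H](C)CC | intermediate
33 | as 32 with 6β-OH | C=C1[C@H]2CC(OC)(OC)[C@@H]([C@H](C)OC(C)=O)[C@H]2[C@@H](C(=C)COCc3ccc(OC)cc3)[C@@H](O)[C@@H]1OC(=O)[C@H](C)CC | intermediate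
34 | ethyl but-2-ynoate | CC#CC(=O)OCC | starting material
35 | ethyl (E)-3-methylpent-2-enoate | CCOC(=O)/C=C(\C)CC | intermediate
36 | (E)-3-methylpent-2-enoic acid | OC(=O)/C=C(\C)CC | intermediate
37 | as 33 with 6β-[(E)-3-methylpent-2-enoate] | C=C1[C@H]2CC(OC)(OC)[C@@H]([C@H](C)OC(C)=O)[C@H]2[C@@H](C(=C)COCc3ccc(OC)cc3)[C@@H](OC(=O)/C=C(\C)CC)[C@@H]1OC(=O)[C@H](C)CC | intermediate
38 | as 37 with 7β-(3-hydroxyprop-1-en-2-yl) | C=C1[C@H]2CC(OC)(OC)[C@@H]([C@H](C)OC(C)=O)[C@H]2[C@@H](C(=C)CO)[C@@H](OC(=O)/C=C(\C)CC)[C@@H]1OC(=O)[C@H](C)CC | intermediate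
39 | as 38 with 7β-[(2R)-2-(hydroxymethyl)oxiran-2-yl] | C=C1[C@H]2CC(OC)(OC)[C@@H]([C@H](C)OC(C)=O)[C@H]2[C@@H]([C@@]3(CO)CO3)[C@@H](OC(=O)/C=C(\C)CC)[C@@H]1OC(=O)[C@H](C)CC | intermediate
40 | as 39 with the (2S)-oxirane-2-carboxylic acid | C=C1[C@H]2CC(OC)(OC)[C@@H]([C@H](C)OC(C)=O)[C@H]2[C@@H]([C@@]3(C(=O)O)CO3)[C@@H](OC(=O)/C=C(\C)CC)[C@@H]1OC(=O)[C@H](C)CC | intermediate
41 | methyl ester of 40 (C2 still the dimethyl ketal) | C=C1[C@H]2CC(OC)(OC)[C@@H]([C@H](C)OC(C)=O)[C@H]2[C@@H]([C@@]3(C(=O)OC)CO3)[C@@H](OC(=O)/C=C(\C)CC)[C@@H]1OC(=O)[C@H](C)CC | intermediate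
42 | CNP0251769.2 | C=C1[C@H]2CC(=O)[C@@H]([C@H](C)OC(C)=O)[C@H]2[C@@H]([C@@]2(C(=O)OC)CO2)[C@@H](OC(=O)/C=C(\C)CC)[C@@H]1OC(=O)[C@H](C)CC | target

**Step count**

Total step count: 32. Longest linear sequence: 30 steps (steps 1–24 and 27–32); steps 25 and 26 form the two-step branch to acid 36.

**Steps most likely to fail**

Step 19 (ring contraction). What may go wrong: the mesylate may leave from the chair in which it is axial, so that the methyl group migrates or a ketal oxygen participates, and residual base may epimerise C1 of the product ketone. Fallback, from mesylate 25: the trigger is changed from a free alkoxide to a Lewis-acid manifold. Et3Al (3 equiv, CH2Cl2, −78 → −30 °C) converts the carbinol into the diethylaluminium alkoxide of 25 F1, in which the aluminium centre assists departure of the mesylate while the alkoxide oxygen pushes the ring bond (Suzuki–Tsuchihashi-type rearrangement of a β-mesyloxy alcohol). No free base is present at any time, and the reaction returns to the route at 27.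

Step 5 (Diels–Alder). What may go wrong: poor facial discrimination by the titanium complex, loss of regiocontrol if the Lewis acid binds the distal carbonyl, a stepwise Mukaiyama–Michael pathway, or tautomerisation of the enedione to the hydroquinone. Fallback, from 7 and 8: the cycloaddition is run without catalyst (toluene, 25–40 °C), where the methoxy group alone directs the same regiochemistry and the endo rule the same relative configuration. It gives 9 as the racemate, that is, together with the enantiomer of adduct 9 F2. Separation of the enantiomers on a chiral stationary phase (preparative SFC, amylose carbamate phase) returns to the route at 9.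

Step 7 (removal of the C3 oxygen). What may go wrong: over-reduction by the borane, incomplete loss of sulfinate, or aromatisation of the ring under the warm acetate conditions. Fallback, from 9: Luche reduction (NaBH4, CeCl3·7H2O, MeOH, −78 °C) reduces only the C3 ketone and gives the C3 β-carbinol of 9 F3. Acetylation (Ac2O, pyridine, DMAP) gives the C3 acetate of 9 F4. SmI2 (THF/MeOH, −78 °C) then cleaves the γ-acetoxy group of the vinylogous ester reductively; the dienolate is protonated to 12 and conjugated with DBU, which returns to the route at 13.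

**Further compounds**

F1 | step 19 | diethylaluminium 1'-alkoxide of mesylate 25 | C=C1[C@H]2CC(OC)(OC)[C@@H](OS(C)(=O)=O)[C@@](C)(O[Al](CC)CC)[C@H]2[C@@H](C(=C)COCc3ccc(OC)cc3)[C@@H](O[Si](C)(C)C(C)(C)C)[C@@H]1O[Si](CC)(CC)CC
F2 | step 5 | enantiomer of adduct 9 | C[C@@H]1[C@@H]2C(=O)C(OC)=CC(=O)[C@@H]2[C@H](C(=C)COCc3ccc(OC)cc3)C(O[Si](C(C)C)(C(C)C)C(C)C)=C1
F3 | step 7 | C3 β-carbinol of 9 | C[C@H]1[C@H]2[C@@H](O)C(OC)=CC(=O)[C@H]2[C@@H](C(=C)COCc3ccc(OC)cc3)C(O[Si](C(C)C)(C(C)C)C(C)C)=C1
F4 | step 7 | C3 acetate of 9 | C[C@H]1[C@H]2[C@@H](OC(C)=O)C(OC)=CC(=O)[C@H]2[C@@H](C(=C)COCc3ccc(OC)cc3)C(O[Si](C(C)C)(C(C)C)C(C)C)=C1
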